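**Retrosynthetic overview**
1. Target 7 ⇐ (S)-5,6,7-trimethoxyflavanone 5 by chelation-directed cleavage of the 5-O-methyl ether only; C2 is untouched.
2. 5 ⇐ chalcone 4 by disconnecting the O1–C2 bond: a catalytic enantioselective 6-endo-trig oxa-Michael ring closure that forms ring C and sets C2.
3. 4 ⇐ acetophenone 1 + aldehyde 2 by Claisen–Schmidt condensation.
4. Rings A and B are bought; ring C is the only ring formed (step 2). The single free phenol of 1 fixes the 5,6,7-regiochemistry.

Assumptions: 1 is bought as such (catalogue item, also sold as 6'-hydroxy-2',3',4'-trimethoxyacetophenone); the enantiomer of the catalyst (from L- or D-tert-leucine) that gives the 2S product, as checked in a first run, is used in step 2.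

Catalyst for step 2 (a reagent, not a route compound, made beforehand as one enantiomer, but written and drawn without its stereodescriptor): 1-[3,5-bis(trifluoromethyl)phenyl]-3-[3,3-dimethyl-1-{[tris(4-methoxyphenyl)-λ5-phosphanylidene]amino}butan-2-yl]thiourea, condensed formula ArNHC(=S)NHCH(tBu)CH2N=P(C6H4-4-OMe)3 with Ar = 3,5-(CF3)2C6H3, SMILES FC(F)(F)c1cc(NC(=S)NC(CN=P(c2ccc(OC)cc2)(c2ccc(OC)cc2)c2ccc(OC)cc2)C(C)(C)C)cc(C(F)(F)F)c1.

**Route**

Step 1
Reactants: 1 1-(2-hydroxy-4,5,6-trimethoxyphenyl)ethan-1-one; 2 3,4-dimethoxybenzaldehyde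
Product: 4 (E)-3-(3,4-dimethoxyphenyl)-1-(2-hydroxy-4,5,6-trimethoxyphenyl)prop-2-en-1-one, via aldol adduct 3 (not isolated)
Conditions: KOH (3 equiv, 50% aq), EtOH, 0 → 23 °C, 36 h; then 1 M HCl to pH 4, 0 °C; recrystallise (EtOH)
Reagents that add atoms: none
Why: Claisen–Schmidt (crossed aldol) condensation: the enolate of 1 adds to non-enolisable 2 and E1cB dehydration of aldol 3 gives the thermodynamically favoured E-enone; in excess KOH the chalcone rests as its phenoxide, which does not ring-close, and cold acidification plus recrystallisation gives 4 free of racemic flavanone; no stereocentre is set.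

Step 2
Reactants: 4 (E)-3-(3,4-dimethoxyphenyl)-1-(2-hydroxy-4,5,6-trimethoxyphenyl)prop-2-en-1-one
Product: 5 (S)-2-(3,4-dimethoxyphenyl)-5,6,7-trimethoxychroman-4-one
Conditions: ArNHC(=S)NHCH(tBu)CH2N=P(C6H4-4-OMe)3 [Ar = 3,5-(CF3)2C6H3] (10 mol%, the enantiomer that delivers (S)-5), toluene (0.1 M), −20 °C, 48 h; then AcOH (0.2 equiv), −20 °C, silica plug
Reagents that add atoms: none
Why: Proposed new method: catalytic enantioselective 6-endo-trig oxa-Michael closure of the O1–C2 bond in an unactivated, electron-rich 2'-hydroxychalcone by a bifunctional iminophosphorane–thiourea superbase, in which the P=N site (far more basic than the tertiary amines that react only sluggishly and unselectively with such chalcones) deprotonates the chelated 2'-OH to a tight aminophosphonium phenoxide ion pair, the thiourea N–H pair binds the enone C=O on the far side of ring A, and the 6'-OMe group keeps the aryl–carbonyl bond twisted so that the two-point-bound substrate is a rapidly interconverting pair of helical conformers of which the tert-butyl/triarylphosphonium wall of the chosen catalyst enantiomer admits the one that puts the phenoxide oxygen on the Si face of C-β, making C–O bond formation enantiodetermining and setting C2 as S; the enolate is then protonated at C3 by P–N–H+ (no stereocentre there) and the base passes to the next molecule of 4, while retro-addition, the racemisation path, stays negligible at −20 °C because 6'-substitution puts the chalcone–flavanone equilibrium far on the flavanone side and the C3–H of 5 is many pK units less acidic than the phenol of 4, hence the acid quench once conversion passes about 90% (recovered 4 is recycled); closest known reaction types are amine–thiourea-catalysed oxa-Michael cyclisation of 2'-hydroxychalcones activated by an α-alkoxycarbonyl group and iminophosphorane-catalysed intramolecular oxa-Michael addition of alcohols to unsaturated esters and amides.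

Step 3
Reactants: 5 (S)-2-(3,4-dimethoxyphenyl)-5,6,7-trimethoxychroman-4-one
Product: 7 (S)-2-(3,4-dimethoxyphenyl)-5-hydroxy-6,7-dimethoxychroman-4-one, via dichloroboryl ether 6 (not isolated)
Conditions: BCl3 (1.5 equiv, 1 M in CH2Cl2), CH2Cl2, −78 → −20 °C, 2 h; then H2O, 0 °C; water/brine wash only, no base
Reagents that add atoms: none
Why: Chelation-directed ether cleavage: BCl3 binds the C4 carbonyl and the peri 5-OMe oxygen in a six-membered chelate, chloride removes only that methyl group by SN2 (as MeCl) to give aryloxyboron dichloride 6, and water hydrolyses 6 to the hydrogen-bonded 5-phenol; C2 is not involved, and the low temperature and base-free work-up are chosen to avoid the two racemisation paths (Lewis-acid ionisation of the benzylic C2–O1 bond and base-mediated retro-oxa-Michael).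

**Compound list**
1 | 1-(2-hydroxy-4,5,6-trimethoxyphenyl)ethan-1-one | CC(=O)c1c(O)cc(OC)c(OC)c1OC | starting material
2 | 3,4-dimethoxybenzaldehyde | COc1ccc(C=O)cc1OC | starting material
3 | rac-3-(3,4-dimethoxyphenyl)-3-hydroxy-1-(2-hydroxy-4,5,6-trimethoxyphenyl)propan-1-one (aldol adduct, dehydrated in the flask) | COc1ccc(C(O)CC(=O)c2c(O)cc(OC)c(OC)c2OC)cc1OC | intermediate
4 | (E)-3-(3,4-dimethoxyphenyl)-1-(2-hydroxy-4,5,6-trimethoxyphenyl)prop-2-en-1-one | COc1ccc(/C=C/C(=O)c2c(O)cc(OC)c(OC)c2OC)cc1OC | intermediate
5 | (S)-2-(3,4-dimethoxyphenyl)-5,6,7-trimethoxychroman-4-one | COc1ccc([C@@H]2CC(=O)c3c(cc(OC)c(OC)c3OC)O2)cc1OC | intermediate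
6 | (S)-5-[(dichloroboranyl)oxy]-2-(3,4-dimethoxyphenyl)-6,7-dimethoxychroman-4-one (boron chelated by the C4 carbonyl, hydrolysed on work-up) | COc1ccc([C@@H]2CC(=O)c3c(cc(OC)c(OC)c3OB(Cl)Cl)O2)cc1OC | intermediate
7 | (S)-2-(3,4-dimethoxyphenyl)-5-hydroxy-6,7-dimethoxychroman-4-one (CNP0122484.1) | COc1ccc([C@@H]2CC(=O)c3c(cc(OC)c(OC)c3O)O2)cc1OC | target

**Step count and risk**
Total steps: 3. Longest linear sequence: 3 (1 → 4 → 5 → 7; 2 is bought).

Steps most likely to fail, in order:

Step 2 (the proposed new step; risks: low rate with the electron-rich acceptor, insufficient ee, erosion of ee by retro-addition). The fallback uses known chemistry, sets out from 4 and comes back at 5. Chalcone 4 is cyclised without stereocontrol (NaOAc, EtOH, reflux) to racemic 2-(3,4-dimethoxyphenyl)-5,6,7-trimethoxychroman-4-one F3. F3 is then submitted to kinetic resolution by asymmetric transfer hydrogenation (RuCl[(R,R)-TsDPEN](p-cymene) 1 mol%, HCO2H/Et3N 5:2, EtOAc, 23 °C, stopped at about 55% conversion). By the usual aryl-ketone model of this catalyst, hydride goes to the face anti to the C2 aryl group of the (R)-enantiomer, which is reduced to the cis-alcohol (2R,4R)-2-(3,4-dimethoxyphenyl)-5,6,7-trimethoxychroman-4-ol F4. The slow-reacting (S)-ketone 5 is recovered by chromatography (at most about 45%) and enters step 3.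

Step 3 (risks: partial racemisation or ring opening at C2–O1 under the Lewis acid, helped by the 4'-methoxy group of ring B; over-demethylation at C6). The fallback sets out from 5 and comes back at 7. It stops relying on stereoretention: 5 is demethylated under robust conditions (AlCl3 3 equiv, MeCN, 23 °C), whatever the loss of ee. The product is then resolved at the end by preparative chiral SFC (amylose tris(3,5-dimethylphenylcarbamate) phase, CO2/MeOH), which removes the mirror-image compound (R)-2-(3,4-dimethoxyphenyl)-5-hydroxy-6,7-dimethoxychroman-4-one F5 and delivers 7.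

Step 1 (risks: slow condensation of the hindered phenoxide–enolate dianion, and some base- or work-up-induced closure to racemic flavanone, which would lower the ee of 5). The fallback sets out from 1 and comes back at 4. The phenol is masked first (NaH, MOMCl, DMF, 0 °C) to give 1-[2-(methoxymethoxy)-4,5,6-trimethoxyphenyl]ethan-1-one F1. As a simple mono-enolate precursor, F1 condenses faster with 2 (KOH, EtOH, 23 °C) and cannot ring-close, giving (E)-3-(3,4-dimethoxyphenyl)-1-[2-(methoxymethoxy)-4,5,6-trimethoxyphenyl]prop-2-en-1-one F2. Brief treatment with 3 M HCl in MeOH at 40 °C removes the acetal and returns 4.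

**Further compounds**
F1 | step 1 | 1-[2-(methoxymethoxy)-4,5,6-trimethoxyphenyl]ethan-1-one | CC(=O)c1c(OCOC)cc(OC)c(OC)c1OC
F2 | step 1 | (E)-3-(3,4-dimethoxyphenyl)-1-[2-(methoxymethoxy)-4,5,6-trimethoxyphenyl]prop-2-en-1-one | COCOc1cc(OC)c(OC)c(OC)c1C(=O)/C=C/c1ccc(OC)c(OC)c1
F3 | step 2 | rac-2-(3,4-dimethoxyphenyl)-5,6,7-trimethoxychroman-4-one | COc1ccc(C2CC(=O)c3c(cc(OC)c(OC)c3OC)O2)cc1OC
F4 | step 2 | (2R,4R)-2-(3,4-dimethoxyphenyl)-5,6,7-trimethoxychroman-4-ol | COc1ccc([C@H]2C[C@@H](O)c3c(cc(OC)c(OC)c3OC)O2)cc1OC
F5 | step 3 | (R)-2-(3,4-dimethoxyphenyl)-5-hydroxy-6,7-dimethoxychroman-4-one | COc1ccc([C@H]2CC(=O)c3c(cc(OC)c(OC)c3O)O2)cc1OC
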